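The vessel is closed and stirred at constant volume, and new partner charges are to run for 25 min beside the runs already made.

| setting | red | ochre | grey | epsilon | alpha | beta | theta |
|---|---|---|---|---|---|---|---|
| substrate | 0.69 M | 0.69 M | 0.69 M | 0.69 M | 0.69 M | 0.69 M | 0.69 M |
| partner | 0.48 equiv | 1.2 equiv | 2.3 equiv | 0.400 equiv | 0.800 equiv | 1.50 equiv | 3.00 equiv |
| free catalyst | 14 mol% | 14 mol% | 14 mol% | 14 mol% | 14 mol% | 14 mol% | 14 mol% |
| remark | run made earlier | run made earlier | run made earlier |  |  |  |  |
| time |  |  |  | 25 min | 25 min | 25 min | 25 min |

| run | time / min | target / % | substrate / % |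
|---|---|---|---|
| red | 2.00 | 6 | 82 |
| red | 6.00 | 19 | 63 |
| red | 12.0 | 17 | 47 |
| red | 20.0 | 9 | 39 |
| red | 25.0 | 6 | 39 |
| ochre | 2.00 | 10 | 77 |
| ochre | 6.00 | 23 | 49 |
| ochre | 12.0 | 30 | 20 |
| ochre | 20.0 | 20 | 4 |
| ochre | 25.0 | 14 | 0 |
| grey | 2.00 | 11 | 78 |
| grey | 6.00 | 26 | 48 |
| grey | 12.0 | 34 | 17 |
| grey | 20.0 | 20 | 2 |
| grey | 25.0 | 10 | 0 |

(readings scatter by 1.5 percentage points)

- "hardly changes" means that all values lie within two and a half points (for a concentration: within two and a half percent of the largest)

- [target] at the end for epsilon, alpha, beta, theta, in this order
- the shape of the row from first to last (hardly changes / rises, then falls / rises all the way / falls, then rises / falls all the way)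

Q: Where does the substrate stop in the red run?

A: It reads 39% at 20.0 min and 39% at 25.0 min, so it has stopped with substrate still present. Ochre, with more partner, reaches 0%, so I take partner to be the limiting reagent in red.

Q: How much substrate did that partner pay for?

A: Red lost 61.0%, but its partner amounts to 48.0% of the substrate. That leaves 13 percentage points over, close to the catalyst loading of 14 mol%.

Q: Couldn't that simply be a ratio of 1.27 substrate per partner?

A: Red cannot tell the two apart. I commit to the subtraction, supposing that each free catalyst takes up one substrate and then waits for partner. For epsilon the stall level, meaning one minus the partner equivalents minus the catalyst loading, is 46.0%. The same sum gives 38.0% for red, against the reading of 39% with a scatter of 1.5 points.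

Q: And the row?

A: In epsilon, by my stall level, 40.0% of the substrate can pass on towards target, so I expect the row to start low. Grey shows the other end, with target falling from 20% to 10% over the last minutes. Ochre, with less partner, goes from 20% to 14% over the same minutes and ends higher than grey, so I expect a rise and then a fall.

The forecast gives 0.035 M, 0.08 M, 0.085 M and 0.055 M, with the shape rises, then falls. It reads the stop this way: “with roughly 1.3 substrate lost per partner”. My own ratio, carried to alpha, asks for 102% of the substrate, whereas my stall level leaves 6.00%.

The flask gives 0.0216 M, 0.0690 M, 0.0834 M and 0.0694 M, with the shape rises, then falls.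

    substrate + free catalyst → catalyst intermediate A (k = 6.80 /M/min)
    partner + catalyst intermediate A → catalyst intermediate B (k = 3.50 /M/min)
    catalyst intermediate B → catalyst intermediate C (k = 1.40 /min)
    catalyst intermediate C ⇌ free catalyst + target (K = 1.20 M, k = 1.80 /min)
    target → over-reaction product (k = 0.150 /min)

Epsilon ends low in part because its target turns on into over-reaction product: with that step taken away, c target at 25 min is 0.275 M instead of 0.0216 M. At that time epsilon has 0.11% of its partner left, catalyst intermediate A, the resting state, holds 99.7% of the catalyst, and the substrate stands at 46.1% against a stall level of 46.0%. Alpha has a stall level of 6.00%, and its substrate reads 8.52% at 25.0 min and 6.00% at 250 min.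

Readings and results come from a simulation for substances that don't exist; scatter was added.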